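Everything rests on cutting the C3–C4 bond of the γ-butyrolactone ring (O1, C2 carbonyl, C3, C4, C5), the bond between the two benzyl-bearing carbons. The precursor is an acyclic 3-arylpropyl diazoacetate in which C4 is still an unfunctionalised CH2 group. A chiral dirhodium carboxamidate turns the diazo carbon (C3) into a carbene that inserts into one enantiotopic C4–H bond, closing the five-membered ring and setting the (R) centre at C4 in one operation. The step exploits the 1,5 relationship of C3 and the C4 methylene across the ester linkage C2–O1–C5. The C3 centre then follows from trans-selective enolate benzylation, and hydrogenolysis frees both phenols.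

Key step: step 4

Remark: Rh2(4R-MPPIM)4 stands for dirhodium tetrakis[methyl (4R)-2-oxo-1-(3-phenylpropanoyl)imidazolidine-4-carboxylate]. This catalyst, glyoxylic acid chloride p-toluenesulfonylhydrazone and LDA solution are assumed to be purchasable reagents.

Step 1
Reactants: 1 3-(3-hydroxy-4-methoxyphenyl)propanoic acid
Product: 2 benzyl 3-[3-(benzyloxy)-4-methoxyphenyl]propanoate
Conditions: BnBr (2.3 equiv), K2CO3 (3 equiv), DMF, 60 °C
Reagents that add atoms: benzyl bromide, BrCc1ccccc1
Why: Williamson etherification of the phenoxide and SN2 O-alkylation of the carboxylate should cap both acidic groups at once, so that neither the later carbene nor the later enolate meets a free O–H.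

Step 2
Reactants: 2 benzyl 3-[3-(benzyloxy)-4-methoxyphenyl]propanoate
Product: 3 3-[3-(benzyloxy)-4-methoxyphenyl]propan-1-ol
Conditions: LiAlH4 (1.5 equiv), THF, 0 °C to rt; aqueous NaOH work-up
Reagents that add atoms: none
Why: Hydride reduction of the ester should give the primary alcohol, the aryl benzyl ether and the aryl methyl ether being inert to LiAlH4.

Step 3
Reactants: 3 3-[3-(benzyloxy)-4-methoxyphenyl]propan-1-ol
Product: 5 3-[3-(benzyloxy)-4-methoxyphenyl]propyl 2-diazoacetate, via tosylhydrazone ester 4 (not isolated)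
Conditions: glyoxylic acid chloride p-toluenesulfonylhydrazone (1.8 equiv), PhNMe2 (1.8 equiv), CH2Cl2, 0 °C; then Et3N (5 equiv), 0 °C to rt
Reagents that add atoms: glyoxylic acid chloride p-toluenesulfonylhydrazone, Cc1ccc(cc1)S(=O)(=O)N/N=C/C(Cl)=O
Why: In this House-type diazoacetate synthesis (Corey–Myers variant) the alcohol is acylated by the acid chloride, and triethylamine then expels p-toluenesulfinate from the tosylhydrazone 4 in a Bamford–Stevens-type elimination that should leave the diazo ester.

Step 4
Reactants: 5 3-[3-(benzyloxy)-4-methoxyphenyl]propyl 2-diazoacetate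
Product: 6 (4R)-4-[3-(benzyloxy)-4-methoxybenzyl]dihydrofuran-2(3H)-one
Conditions: Rh2(4R-MPPIM)4 (1 mol %), CH2Cl2, reflux, syringe-pump addition of 5 over about 10 h
Reagents that add atoms: none
Why: Loss of N2 from 5 at the dirhodium core gives an electrophilic rhodium-bound carbene whose carbon (future C3) inserts into a C–H bond of the central chain methylene (future C4) through a concerted three-centre transition state, forming the C3–C4 bond. The closest known reaction type is the intramolecular carbene C–H insertion of alkyl diazoacetates to γ-butyrolactones under chiral carboxamidate complexes of divalent rhodium. The five-membered lactone ring (O1, C2, C3, C4, C5) closes by 1,5-insertion, the ester already holding C2–O1–C5 and the carbene reaching the methylene two atoms beyond the ester oxygen. The new C4 centre is set under catalyst control: the chiral imidazolidinone carboxylate ligands around rhodium select one of the two enantiotopic C4–H bonds, the (4R) ligand series being expected to deliver the (R) lactone (the mirror-image catalyst serves if the sense proves opposite). The step needs site selectivity for the C4 methylene over the O-bound C5 methylene (four-membered ring), the benzylic methylene (six-membered ring) and the electron-rich arene, and chemoselectivity over carbene dimerisation. The 1,5 geometry of the ester tether, the low electrophilicity of the carboxamidate-bound carbene and slow addition at high dilution should secure this, and the benzyl-capped phenol removes the O–H insertion pathway.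

Step 5
Reactants: 7 [4-(benzyloxy)-3-methoxyphenyl]methanol
Product: 8 1-(benzyloxy)-4-(bromomethyl)-2-methoxybenzene
Conditions: PBr3 (0.4 equiv), Et2O, 0 °C; used at once
Reagents that add atoms: phosphorus tribromide, BrP(Br)Br
Why: Bromination of a benzylic alcohol with PBr3 (SN2 displacement of the phosphite ester by bromide) should be fast at 0 °C, and using the electron-rich bromide directly avoids its decomposition on storage.

Step 6
Reactants: 6 (4R)-4-[3-(benzyloxy)-4-methoxybenzyl]dihydrofuran-2(3H)-one; 8 1-(benzyloxy)-4-(bromomethyl)-2-methoxybenzene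
Product: 10 (3R,4R)-3-[4-(benzyloxy)-3-methoxybenzyl]-4-[3-(benzyloxy)-4-methoxybenzyl]dihydrofuran-2(3H)-one, via lithium enolate 9 (not isolated)
Conditions: LDA (1.1 equiv), THF, −78 °C; then 8 (1.2 equiv), DMPU, −78 to −40 °C
Reagents that add atoms: none
Why: In this enolate alkylation (SN2) LDA removes a C3 proton of 6 and the benzylic bromide approaches the planar enolate 9 on the face opposite the C4 arylmethyl group, so the new C3 centre should be set trans to C4 by substrate control, giving the (3R,4R) configuration.

Step 7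
Reactants: 10 (3R,4R)-3-[4-(benzyloxy)-3-methoxybenzyl]-4-[3-(benzyloxy)-4-methoxybenzyl]dihydrofuran-2(3H)-one
Product: 11 (3R,4R)-3-(4-hydroxy-3-methoxybenzyl)-4-(3-hydroxy-4-methoxybenzyl)dihydrofuran-2(3H)-one
Conditions: H2 (1 atm), 10% Pd/C, EtOAc–EtOH, rt
Reagents that add atoms: none
Why: Heterogeneous hydrogenolysis of the two aryl benzyl ethers should free both phenols under neutral conditions that touch neither the lactone nor the epimerisable C3 centre.

Compound list
1 | 3-(3-hydroxy-4-methoxyphenyl)propanoic acid | COc1ccc(CCC(=O)O)cc1O | starting material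
2 | benzyl 3-[3-(benzyloxy)-4-methoxyphenyl]propanoate | COc1ccc(CCC(=O)OCc2ccccc2)cc1OCc1ccccc1 | intermediate
3 | 3-[3-(benzyloxy)-4-methoxyphenyl]propan-1-ol | COc1ccc(CCCO)cc1OCc1ccccc1 | intermediate
4 | 3-[3-(benzyloxy)-4-methoxyphenyl]propyl (E)-2-(2-tosylhydrazinylidene)acetate (not isolated) | COc1ccc(CCCOC(=O)/C=N/NS(=O)(=O)c2ccc(C)cc2)cc1OCc1ccccc1 | intermediate
5 | 3-[3-(benzyloxy)-4-methoxyphenyl]propyl 2-diazoacetate | COc1ccc(CCCOC(=O)C=[N+]=[N-])cc1OCc1ccccc1 | intermediate
6 | (4R)-4-[3-(benzyloxy)-4-methoxybenzyl]dihydrofuran-2(3H)-one | COc1ccc(C[C@H]2COC(=O)C2)cc1OCc1ccccc1 | intermediate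
7 | [4-(benzyloxy)-3-methoxyphenyl]methanol | COc1cc(CO)ccc1OCc1ccccc1 | starting material
8 | 1-(benzyloxy)-4-(bromomethyl)-2-methoxybenzene | COc1cc(CBr)ccc1OCc1ccccc1 | intermediate
9 | lithium (4R)-4-[3-(benzyloxy)-4-methoxybenzyl]-4,5-dihydrofuran-2-olate (not isolated) | COc1ccc(C[C@H]2COC(O[Li])=C2)cc1OCc1ccccc1 | intermediate
10 | (3R,4R)-3-[4-(benzyloxy)-3-methoxybenzyl]-4-[3-(benzyloxy)-4-methoxybenzyl]dihydrofuran-2(3H)-one | COc1ccc(C[C@H]2COC(=O)[C@@H]2Cc2ccc(OCc3ccccc3)c(OC)c2)cc1OCc1ccccc1 | intermediate
11 | (3R,4R)-3-(4-hydroxy-3-methoxybenzyl)-4-(3-hydroxy-4-methoxybenzyl)dihydrofuran-2(3H)-one | COc1ccc(C[C@H]2COC(=O)[C@@H]2Cc2ccc(O)c(OC)c2)cc1O | target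

Total step count: 7
Longest linear sequence: 6 steps (steps 1, 2, 3, 4, 6 and 7)

Steps most likely to fail

Step 4. The carbene may be diverted into attack on the electron-rich arene, insertion at the benzylic or O-bound methylene, or dimerisation, or the discrimination of the enantiotopic C4–H bonds may be insufficient. The fallback sets out from 2 and comes back at 6 by auxiliary-controlled alkylation. Ester 2 is saponified (LiOH, THF–H2O) to 3-[3-(benzyloxy)-4-methoxyphenyl]propanoic acid F1. Pivaloyl chloride and Et3N convert it into 3-[3-(benzyloxy)-4-methoxyphenyl]propanoic pivalic anhydride F2 (not isolated), which acylates (S)-4-benzyloxazolidin-2-one in the presence of LiCl to give (4S)-4-benzyl-3-{3-[3-(benzyloxy)-4-methoxyphenyl]propanoyl}oxazolidin-2-one F3. NaHMDS in THF at −78 °C forms sodium (Z)-1-[(4S)-4-benzyl-2-oxooxazolidin-3-yl]-3-[3-(benzyloxy)-4-methoxyphenyl]prop-1-en-1-olate F4 (not isolated). tert-Butyl bromoacetate alkylates it on the face remote from the auxiliary benzyl group, giving tert-butyl (3R)-3-[3-(benzyloxy)-4-methoxybenzyl]-4-[(4S)-4-benzyl-2-oxooxazolidin-3-yl]-4-oxobutanoate F5. LiBH4 removes the auxiliary reductively to give tert-butyl (3R)-3-[3-(benzyloxy)-4-methoxybenzyl]-4-hydroxybutanoate F6, and catalytic p-TsOH in warm toluene closes it to lactone 6.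

Step 6. Over-alkylation, proton exchange between product and enolate, decomposition of the electron-rich benzylic bromide before it is captured, or incomplete trans selectivity may erode the step. The fallback sets out from 6 and comes back at 11, replacing alkylation by an aldol addition. Enolate 9 (LDA, THF, −78 °C) is added to commercial 4-(benzyloxy)-3-methoxybenzaldehyde (COc1cc(C=O)ccc1OCc1ccccc1), anti to the C4 substituent. This should give trans (3S,4R)-4-[3-(benzyloxy)-4-methoxybenzyl]-3-{[4-(benzyloxy)-3-methoxyphenyl](hydroxy)methyl}dihydrofuran-2(3H)-one F7 as a mixture of carbinol epimers, which is of no consequence. Hydrogenolysis (H2, Pd(OH)2/C, EtOH–AcOH) then removes the electron-rich benzylic hydroxyl together with both benzyl ethers and leads directly to 11.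

Step 3. Base-induced fragmentation of the tosylhydrazone may stall, or the acid-sensitive diazo ester may be lost during isolation. The fallback sets out from 3 and comes back at 5 by building the diazo group through N-alkylation instead of acylation. Bromoacetyl bromide (NaHCO3, MeCN, 0 °C) converts 3 into 3-[3-(benzyloxy)-4-methoxyphenyl]propyl 2-bromoacetate F8. N,N'-Ditosylhydrazine and DBU (THF, 0 °C) then give 3-[3-(benzyloxy)-4-methoxyphenyl]propyl 2-[1,2-bis(p-tolylsulfonyl)hydrazinyl]acetate F9 (not isolated), which sheds two sulfinate groups under DBU to give 5.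

Further compounds
F1 | step 4 | 3-[3-(benzyloxy)-4-methoxyphenyl]propanoic acid | COc1ccc(CCC(=O)O)cc1OCc1ccccc1
F2 | step 4 | 3-[3-(benzyloxy)-4-methoxyphenyl]propanoic pivalic anhydride | COc1ccc(CCC(=O)OC(=O)C(C)(C)C)cc1OCc1ccccc1
F3 | step 4 | (4S)-4-benzyl-3-{3-[3-(benzyloxy)-4-methoxyphenyl]propanoyl}oxazolidin-2-one | COc1ccc(CCC(=O)N2[C@@H](Cc3ccccc3)COC2=O)cc1OCc1ccccc1
F4 | step 4 | sodium (Z)-1-[(4S)-4-benzyl-2-oxooxazolidin-3-yl]-3-[3-(benzyloxy)-4-methoxyphenyl]prop-1-en-1-olate | COc1ccc(C/C=C(\[O-])N2[C@@H](Cc3ccccc3)COC2=O)cc1OCc1ccccc1.[Na+]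
F5 | step 4 | tert-butyl (3R)-3-[3-(benzyloxy)-4-methoxybenzyl]-4-[(4S)-4-benzyl-2-oxooxazolidin-3-yl]-4-oxobutanoate | COc1ccc(C[C@H](CC(=O)OC(C)(C)C)C(=O)N2[C@@H](Cc3ccccc3)COC2=O)cc1OCc1ccccc1
F6 | step 4 | tert-butyl (3R)-3-[3-(benzyloxy)-4-methoxybenzyl]-4-hydroxybutanoate | COc1ccc(C[C@H](CC(=O)OC(C)(C)C)CO)cc1OCc1ccccc1
F7 | step 6 | (3S,4R)-4-[3-(benzyloxy)-4-methoxybenzyl]-3-{[4-(benzyloxy)-3-methoxyphenyl](hydroxy)methyl}dihydrofuran-2(3H)-one, both carbinol epimers | COc1ccc(C[C@H]2COC(=O)[C@@H]2C(O)c2ccc(OCc3ccccc3)c(OC)c2)cc1OCc1ccccc1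
F8 | step 3 | 3-[3-(benzyloxy)-4-methoxyphenyl]propyl 2-bromoacetate | COc1ccc(CCCOC(=O)CBr)cc1OCc1ccccc1
F9 | step 3 | 3-[3-(benzyloxy)-4-methoxyphenyl]propyl 2-[1,2-bis(p-tolylsulfonyl)hydrazinyl]acetate | COc1ccc(CCCOC(=O)CN(NS(=O)(=O)c2ccc(C)cc2)S(=O)(=O)c2ccc(C)cc2)cc1OCc1ccccc1
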